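**Assumption:** in step 1 the antipode of the bis(sulfonamide) diol ligand is chosen that delivers the alkyl group to the Si face of the ketone (1S carbinol); both antipodes are accessible.

## Retrosynthetic overview

1. Target 20 comes from desilylation of 19; the central C–C bond of the (E,E)-diene is made by oxidative homocoupling of two identical (E)-dienylboron halves (17/18), each from a Heck reaction of cyclohexenyl triflate 15 with a vinylboron unit.
2. The side-chain oxiranes are set by Shi epoxidation at the triflate stage (14 to 15), where the ring alkene is deactivated.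
3. The cyclohexene ring comes from a one-carbon ring expansion of cyclopentanone 8: a carbenoid 1,2-shift of the quaternary carbon, with the regiodefined enolate caught as triflate 14.
4. The quaternary/carbinol pair of 8 comes from a stereospecific semipinacol 1,2-shift of the homoprenyl group in epoxy alcohol 6, itself from enantioselective dialkylzinc addition to 2-methylcyclopent-2-enone and directed epoxidation.
5. Ring order: cyclopentane (bought), fused oxirane (step 1, consumed in step 2), cyclohexene (step 3), side-chain oxirane (step 4).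

## Route

Step 1
Reactants: 1 2-methylcyclopent-2-en-1-one; 2 5-bromo-2-methylpent-2-ene
Product: 6 (1S,2R,5S)-1-methyl-2-(4-methylpent-3-en-1-yl)-6-oxabicyclo[3.1.0]hexan-2-ol, via Grignard reagent 3 (not isolated), via dialkylzinc 4 (not isolated), via tertiary allylic alkoxide 5 (not isolated)
Conditions: 2 (3.3 equiv), Mg, Et2O; ZnCl2 (1.65 equiv), then 1,4-dioxane, filter; add to 1, Ti(OiPr)4 (1.2 equiv), bis(hydroxycamphorsulfonamide) ligand of trans-cyclohexane-1,2-diamine (10 mol %), toluene/hexane, rt; then TBHP (in decane, 3 equiv), −20 → 0 °C; aq. NH4Cl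
Reagents that add atoms: tert-butyl hydroperoxide (TBHP), CC(C)(C)OO
Why: Titanium-catalysed enantioselective 1,2-addition of a dialkylzinc to an α-substituted cyclic enone (Yus–Walsh type) sets the carbinol centre by Si-face alkyl transfer, and the resulting metal alkoxide directs a Sharpless-type titanium/TBHP epoxidation to its own face, so the oxirane is formed syn to the oxygen while the remote trisubstituted alkene is untouched.

Step 2
Reactants: 6 (1S,2R,5S)-1-methyl-2-(4-methylpent-3-en-1-yl)-6-oxabicyclo[3.1.0]hexan-2-ol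
Product: 8 (2R,3S)-3-[(tert-butyldimethylsilyl)oxy]-2-methyl-2-(4-methylpent-3-en-1-yl)cyclopentan-1-one, via hydroxy ketone 7 (not isolated)
Conditions: BF3·OEt2 (0.3 equiv), CH2Cl2, −78 → −40 °C; then 2,6-lutidine (3 equiv), TBSOTf (1.5 equiv), −40 → 0 °C
Reagents that add atoms: tert-butyldimethylsilyl trifluoromethanesulfonate (TBSOTf), CC(C)(C)[Si](C)(C)OS(=O)(=O)C(F)(F)F
Why: Semipinacol rearrangement of a 2,3-epoxy alcohol: the homoprenyl group, anti-periplanar to the breaking tertiary C–O bond, shifts with inversion at the migration terminus while the oxygen stays on C3 with retention, so the new quaternary carbon carries methyl cis and the chain trans to the C3 oxygen, which is then silylated in the same flask.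

Step 3
Reactants: 8 (2R,3S)-3-[(tert-butyldimethylsilyl)oxy]-2-methyl-2-(4-methylpent-3-en-1-yl)cyclopentan-1-one; 9 dibromomethane
Product: 14 (3S,4S)-4-[(tert-butyldimethylsilyl)oxy]-3-methyl-3-(4-methylpent-3-en-1-yl)cyclohex-1-en-1-yl trifluoromethanesulfonate, via dibromomethyllithium 10 (not isolated), via lithium alkoxide adduct 11 (not isolated), via β-oxido carbenoid 12 (not isolated), via lithium enolate 13 (not isolated)
Conditions: 9 (1.3 equiv), LiN(iPr)2 (1.25 equiv), THF, −78 °C; 8, −78 °C; n-BuLi (2.5 equiv), −95 → −30 °C; PhNTf2 (3 equiv), −78 → 0 °C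
Reagents that add atoms: N-phenylbis(trifluoromethanesulfonimide) (PhNTf2), O=S(=O)(N(c1ccccc1)S(=O)(=O)C(F)(F)F)C(F)(F)F
Why: Proposed new method: an interrupted Taguchi–Yamamoto–Nozaki homologation in which Br/Li exchange on adduct 11 gives the β-oxido carbenoid, the alkoxide drives a 1,2-shift of the more electron-rich, fully substituted C2 (retention at the migrating carbon) with loss of LiBr, and the lithium enolate so formed, whose C=C lies between the old carbonyl carbon and the inserted CH, is O-sulfonylated in the same flask to the ring-expanded alkenyl triflate; the closest known reaction is the β-oxido carbenoid ring enlargement of cycloalkanones with protic quench, not yet shown for a quaternary β-silyloxy migrating carbon or with triflate capture.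

Step 4
Reactants: 14 (3S,4S)-4-[(tert-butyldimethylsilyl)oxy]-3-methyl-3-(4-methylpent-3-en-1-yl)cyclohex-1-en-1-yl trifluoromethanesulfonate
Product: 15 (3S,4S)-4-[(tert-butyldimethylsilyl)oxy]-3-{2-[(2R)-3,3-dimethyloxiran-2-yl]ethyl}-3-methylcyclohex-1-en-1-yl trifluoromethanesulfonate
Conditions: D-fructose-derived Shi ketone (0.3 equiv), KHSO5 (as 2KHSO5·KHSO4·K2SO4, 1.4 equiv), K2CO3, Bu4NHSO4 (cat.), MeCN/dimethoxymethane/aq. Na2B4O7 buffer (pH 10.5), 0 °C
Reagents that add atoms: potassium peroxymonosulfate (KHSO5), [K+].[O-]S(=O)(=O)OO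
Why: Shi asymmetric epoxidation: the chiral dioxirane attacks only the electron-rich trisubstituted side-chain alkene (the alkenyl triflate is deactivated), and the D-fructose-derived ketone delivers oxygen through the spiro transition state to give the (R)-oxirane under catalyst control.

Step 5
Reactants: 15 (3S,4S)-4-[(tert-butyldimethylsilyl)oxy]-3-{2-[(2R)-3,3-dimethyloxiran-2-yl]ethyl}-3-methylcyclohex-1-en-1-yl trifluoromethanesulfonate; 16 vinylboronic acid MIDA ester (2-ethenyl-6-methyl-1,3,6,2-dioxazaborocane-4,8-dione)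
Product: 17 2-[(E)-2-[(3S,4S)-4-[(tert-butyldimethylsilyl)oxy]-3-{2-[(2R)-3,3-dimethyloxiran-2-yl]ethyl}-3-methylcyclohex-1-en-1-yl]ethenyl]-6-methyl-1,3,6,2-dioxazaborocane-4,8-dione
Conditions: Pd(OAc)2 (5 mol %), P(o-tol)3 (12 mol %), Et3N (3 equiv), MeCN, 70 °C
Reagents that add atoms: none
Why: Mizoroki–Heck reaction: the alkenylpalladium species adds to the unsubstituted terminus of the vinylboronate and syn β-hydride elimination gives the (E)-alkene, while the sp3-hybridised MIDA boronate cannot transmetalate under anhydrous conditions and the oxirane and silyl ether are inert.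

Step 6
Reactants: 17 (two molecules) 2-[(E)-2-[(3S,4S)-4-[(tert-butyldimethylsilyl)oxy]-3-{2-[(2R)-3,3-dimethyloxiran-2-yl]ethyl}-3-methylcyclohex-1-en-1-yl]ethenyl]-6-methyl-1,3,6,2-dioxazaborocane-4,8-dione
Product: 19 (1E,3E)-1,4-bis[(3S,4S)-4-[(tert-butyldimethylsilyl)oxy]-3-{2-[(2R)-3,3-dimethyloxiran-2-yl]ethyl}-3-methylcyclohex-1-en-1-yl]buta-1,3-diene, via dienylboronic acid 18 (not isolated)
Conditions: Pd(OAc)2 (10 mol %), aq. K3PO4 (3 M, 6 equiv), THF, O2 (1 atm), 23 → 45 °C
Reagents that add atoms: none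
Why: Slow-release hydrolysis of the MIDA boronate followed by palladium-catalysed oxidative homocoupling of the alkenylboronic acid (double transmetalation to divalent palladium, reductive elimination with retention of both alkene geometries, reoxidation of zerovalent palladium by O2) forms the central C–C bond of the (E,E)-diene.

Step 7
Reactants: 19 (1E,3E)-1,4-bis[(3S,4S)-4-[(tert-butyldimethylsilyl)oxy]-3-{2-[(2R)-3,3-dimethyloxiran-2-yl]ethyl}-3-methylcyclohex-1-en-1-yl]buta-1,3-diene
Product: 20 (1S,1'S,2S,2'S)-4,4'-[(1E,3E)-buta-1,3-diene-1,4-diyl]bis(2-{2-[(2R)-3,3-dimethyloxiran-2-yl]ethyl}-2-methylcyclohex-3-en-1-ol), the target CNP0229121.5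
Conditions: TBAF (6 equiv), AcOH (6 equiv), THF, 0 → 40 °C
Reagents that add atoms: none
Why: Fluoride-induced cleavage of the two silyl ethers, buffered with acetic acid so that the liberated alkoxides do not open the oxiranes; no stereocentre or alkene is touched.

## Compound list

1 | 2-methylcyclopent-2-en-1-one | CC1=CCCC1=O | starting material
2 | 5-bromo-2-methylpent-2-ene | CC(C)=CCCBr | starting material
3 | (4-methylpent-3-en-1-yl)magnesium bromide | CC(C)=CCC[Mg]Br | intermediate (not isolated)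
4 | bis(4-methylpent-3-en-1-yl)zinc | CC(C)=CCC[Zn]CCC=C(C)C | intermediate (not isolated)
5 | (1S)-2-methyl-1-(4-methylpent-3-en-1-yl)cyclopent-2-en-1-ol, present as its zinc/titanium alkoxide | CC(C)=CCC[C@@]1(O)CCC=C1C | intermediate (not isolated)
6 | (1S,2R,5S)-1-methyl-2-(4-methylpent-3-en-1-yl)-6-oxabicyclo[3.1.0]hexan-2-ol | CC(C)=CCC[C@@]1(O)CC[C@@H]2O[C@]12C | intermediate
7 | (2R,3S)-3-hydroxy-2-methyl-2-(4-methylpent-3-en-1-yl)cyclopentan-1-one | CC(C)=CCC[C@@]1(C)C(=O)CC[C@@H]1O | intermediate (not isolated)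
8 | (2R,3S)-3-[(tert-butyldimethylsilyl)oxy]-2-methyl-2-(4-methylpent-3-en-1-yl)cyclopentan-1-one | CC(C)=CCC[C@@]1(C)C(=O)CC[C@@H]1O[Si](C)(C)C(C)(C)C | intermediate
9 | dibromomethane | BrCBr | starting material
10 | dibromomethyllithium | [Li]C(Br)Br | intermediate (not isolated)
11 | lithium (2R,3S)-3-[(tert-butyldimethylsilyl)oxy]-1-(dibromomethyl)-2-methyl-2-(4-methylpent-3-en-1-yl)cyclopentan-1-olate (C1 epimers; this centre becomes sp2) | CC(C)=CCC[C@@]1(C)C(O[Li])(C(Br)Br)CC[C@@H]1O[Si](C)(C)C(C)(C)C | intermediate (not isolated)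
12 | lithium (2R,3S)-1-[bromo(lithio)methyl]-3-[(tert-butyldimethylsilyl)oxy]-2-methyl-2-(4-methylpent-3-en-1-yl)cyclopentan-1-olate (β-oxido carbenoid) | CC(C)=CCC[C@@]1(C)C(O[Li])(C([Li])Br)CC[C@@H]1O[Si](C)(C)C(C)(C)C | intermediate (not isolated)
13 | lithium (3S,4S)-4-[(tert-butyldimethylsilyl)oxy]-3-methyl-3-(4-methylpent-3-en-1-yl)cyclohex-1-en-1-olate | CC(C)=CCC[C@@]1(C)C=C(O[Li])CC[C@@H]1O[Si](C)(C)C(C)(C)C | intermediate (not isolated)
14 | (3S,4S)-4-[(tert-butyldimethylsilyl)oxy]-3-methyl-3-(4-methylpent-3-en-1-yl)cyclohex-1-en-1-yl trifluoromethanesulfonate | CC(C)=CCC[C@@]1(C)C=C(OS(=O)(=O)C(F)(F)F)CC[C@@H]1O[Si](C)(C)C(C)(C)C | intermediate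
15 | (3S,4S)-4-[(tert-butyldimethylsilyl)oxy]-3-{2-[(2R)-3,3-dimethyloxiran-2-yl]ethyl}-3-methylcyclohex-1-en-1-yl trifluoromethanesulfonate | CC1(C)O[C@@H]1CC[C@@]1(C)C=C(OS(=O)(=O)C(F)(F)F)CC[C@@H]1O[Si](C)(C)C(C)(C)C | intermediate
16 | vinylboronic acid, used as its MIDA ester (2-ethenyl-6-methyl-1,3,6,2-dioxazaborocane-4,8-dione; MIDA is a protecting group) | C=CB1OC(=O)CN(C)CC(=O)O1 | starting material
17 | 2-[(E)-2-[(3S,4S)-4-[(tert-butyldimethylsilyl)oxy]-3-{2-[(2R)-3,3-dimethyloxiran-2-yl]ethyl}-3-methylcyclohex-1-en-1-yl]ethenyl]-6-methyl-1,3,6,2-dioxazaborocane-4,8-dione | CC1(C)O[C@@H]1CC[C@@]1(C)C=C(/C=C/B2OC(=O)CN(C)CC(=O)O2)CC[C@@H]1O[Si](C)(C)C(C)(C)C | intermediate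
18 | [(E)-2-[(3S,4S)-4-[(tert-butyldimethylsilyl)oxy]-3-{2-[(2R)-3,3-dimethyloxiran-2-yl]ethyl}-3-methylcyclohex-1-en-1-yl]ethenyl]boronic acid | CC1(C)O[C@@H]1CC[C@@]1(C)C=C(/C=C/B(O)O)CC[C@@H]1O[Si](C)(C)C(C)(C)C | intermediate (not isolated)
19 | (1E,3E)-1,4-bis[(3S,4S)-4-[(tert-butyldimethylsilyl)oxy]-3-{2-[(2R)-3,3-dimethyloxiran-2-yl]ethyl}-3-methylcyclohex-1-en-1-yl]buta-1,3-diene | CC1(C)O[C@@H]1CC[C@@]1(C)C=C(/C=C/C=C/C2=C[C@](C)(CC[C@H]3OC3(C)C)[C@@H](O[Si](C)(C)C(C)(C)C)CC2)CC[C@@H]1O[Si](C)(C)C(C)(C)C | intermediate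
20 | (1S,1'S,2S,2'S)-4,4'-[(1E,3E)-buta-1,3-diene-1,4-diyl]bis(2-{2-[(2R)-3,3-dimethyloxiran-2-yl]ethyl}-2-methylcyclohex-3-en-1-ol) | CC1(C)O[C@@H]1CC[C@@]1(C)C=C(/C=C/C=C/C2=C[C@](C)(CC[C@H]3OC3(C)C)[C@@H](O)CC2)CC[C@@H]1O | target

## Step count and risks

Total step count: 7. Longest linear sequence: 7 (the route is linear; the organozinc of step 1 is made and used without isolation).

The three steps most likely to fail:

**Step 3 (the proposed new ring expansion/triflation).** The risks are incomplete migration of the hindered quaternary carbon and poor capture of the enolate in a flask that also holds amide, LiBr and butyl bromide. The fallback uses the published stepwise chemistry with a silyl enol ether relay. It sets out from 8 and comes back at 14. Dibromomethyllithium is added to 8 and, after NH4Cl quench, (2R,3S)-3-[(tert-butyldimethylsilyl)oxy]-1-(dibromomethyl)-2-methyl-2-(4-methylpent-3-en-1-yl)cyclopentan-1-ol F4 is isolated. F4 is treated with n-BuLi (2.2 equiv, THF, −95 → 0 °C), the known β-oxido carbenoid ring enlargement, and the enolate is quenched with TMSCl to give {[(3S,4S)-4-[(tert-butyldimethylsilyl)oxy]-3-methyl-3-(4-methylpent-3-en-1-yl)cyclohex-1-en-1-yl]oxy}trimethylsilane F5. F5 can be purified and its regiochemistry checked by NMR. MeLi (THF, 0 °C) then regenerates the salt-free lithium enolate 13 regiospecifically, and PhNTf2 gives 14.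

**Step 6 (oxidative homocoupling of a polyenylboron species).** The risks are protodeboronation and low conversion. The fallback replaces homocoupling by a cross-coupling of two differentiated halves. It sets out from 17 and comes back at 19. Half of 17 is hydrolysed (1 M NaOH, THF) to boronic acid 18 and iododeboronated with N-iodosuccinimide (MeCN, 0 °C, dark) to tert-butyl{[(1S,2S)-2-{2-[(2R)-3,3-dimethyloxiran-2-yl]ethyl}-4-[(E)-2-iodoethenyl]-2-methylcyclohex-3-en-1-yl]oxy}dimethylsilane F6. The other half of 17 is coupled with F6 under slow-release Suzuki–Miyaura conditions (Pd(OAc)2, SPhos, aq. K3PO4, THF, 45 °C) to give 19.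

**Step 1 (enantioselective addition of a non-commercial, functionalised dialkylzinc, then directed epoxidation).** The risks are residual magnesium salts eroding ee and sluggish alkyl transfer. The fallback sets the configuration by reagent-controlled reduction instead. It sets out from 1 and comes back at 6. CBS reduction of 1 ((S)-Me-CBS oxazaborolidine, BH3·SMe2, THF, −20 °C) gives (R)-2-methylcyclopent-2-en-1-ol F1. Hydroxyl-directed epoxidation (VO(acac)2, TBHP, CH2Cl2, 0 °C) gives (1R,2R,5S)-1-methyl-6-oxabicyclo[3.1.0]hexan-2-ol F2. Dess–Martin oxidation gives (1S,5S)-1-methyl-6-oxabicyclo[3.1.0]hexan-2-one F3. Grignard reagent 3 with CeCl3 (THF, −78 °C) adds anti to the oxirane oxygen to give 6.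

## Further compounds

F1 | step 1 | (R)-2-methylcyclopent-2-en-1-ol | O[C@@H]1CCC=C1C
F2 | step 1 | (1R,2R,5S)-1-methyl-6-oxabicyclo[3.1.0]hexan-2-ol | O[C@@H]1CC[C@@H]2O[C@]12C
F3 | step 1 | (1S,5S)-1-methyl-6-oxabicyclo[3.1.0]hexan-2-one | O=C1CC[C@@H]2O[C@]12C
F4 | step 3 | (2R,3S)-3-[(tert-butyldimethylsilyl)oxy]-1-(dibromomethyl)-2-methyl-2-(4-methylpent-3-en-1-yl)cyclopentan-1-ol (C1 epimers) | CC(C)=CCC[C@@]1(C)C(O)(C(Br)Br)CC[C@@H]1O[Si](C)(C)C(C)(C)C
F5 | step 3 | {[(3S,4S)-4-[(tert-butyldimethylsilyl)oxy]-3-methyl-3-(4-methylpent-3-en-1-yl)cyclohex-1-en-1-yl]oxy}trimethylsilane | CC(C)=CCC[C@@]1(C)C=C(O[Si](C)(C)C)CC[C@@H]1O[Si](C)(C)C(C)(C)C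
F6 | step 6 | tert-butyl{[(1S,2S)-2-{2-[(2R)-3,3-dimethyloxiran-2-yl]ethyl}-4-[(E)-2-iodoethenyl]-2-methylcyclohex-3-en-1-yl]oxy}dimethylsilane | CC1(C)O[C@@H]1CC[C@@]1(C)C=C(/C=C/I)CC[C@@H]1O[Si](C)(C)C(C)(C)C
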